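Divide the rate at which Z is lost by the rate at which it forms, and time drops out of the reckoning; that quotient was where I began.

| flask | X | G | time |
|---|---|---|---|
| amber | 250 mM | 300 mM |  |
| teal | 380 mM | 300 mM |  |
| green | 250 mM | 900 mM |  |
| red | 1000 mM | 1200 mM | 13 min |

| run | time / min | [Z] / mM |
|---|---|---|
| amber run | 2.2 | 19.2 |
| amber run | 4.3 | 30.4 |
| amber run | 6.5 | 38.0 |
| amber run | 8.7 | 46.4 |
| amber run | 11 | 48.8 |
| amber run | 13 | 51.3 |
| teal run | 2.2 | 28.2 |
| teal run | 4.3 | 43.4 |
| teal run | 6.5 | 54.7 |
| teal run | 8.7 | 62.0 |
| teal run | 11 | 67.7 |
| teal run | 13 | 68.7 |
| green run | 2.2 | 47.4 |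
| green run | 4.3 | 64.7 |
| green run | 6.5 | 68.9 |
| green run | 8.7 | 65.0 |
| green run | 11 | 57.2 |
| green run | 13 | 51.1 |

(scatter of a reading: 0.8 mM)

- the power of [G] that the first rate follows, about the charge of the amber run; measure it at two percent of X made into Z
- the power of [X] that the first rate follows, about the charge of the amber run; measure it at two percent of X made into Z (one fixed amount of Z, the same in the runs compared)
- Z in the red run at 13 min, as a share of the X charged

- Overall: X + G -> Z.
- Constant volume, constant temperature.
- An order is taken over about fifteen percent of the charge, up and down.

1. In the green run Z read 68.9 mM at 6.5 min and then fell to 51.1 mM, so something consumed it. I assumed two rates, formation proportional to [X][G] and loss proportional to [Z][G], so that [G] cancelled from their quotient as well.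

2. Extrapolating the first two green readings gave a starting rate of 28.4 mM/min, so for the green run, pseudo-first-order as a first approximation with [G] at 900 mM above [X] at 250 mM, I estimated the first-order constant of X at 0.113 /min.

3. I took the highest green reading as the peak and set the two rates equal there, so that on my assumption the loss constant over the formation constant equalled [X]/[Z] at that time. With [X] reckoned at 120 mM, I estimated this selectivity factor at 1.74.

4. For the red run, the time-free curve gives [Z]/[X]₀ = (x^κ − x)/(1 − κ), where x is the fraction of X left and κ is that factor. Dividing the green constant by the green [G] to carry it over, and setting aside the [G] that loss takes, I reckoned [X] in the red run at 13 min as 301 mM, which gave a share of 24.0%.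

5. The forecast gave orders of 0.93 in [G] and 0.92 in [X], and 17% in the red run, having judged that “Z is being consumed”.

6. The simulation gave orders of 1.1 in [G] and 1.1 in [X], and 21.1% in the red run, below my share.

    X + G → Z (0.1338 /M/min)
    Z + G → E (0.2190 /M/min)
    X + G + Z → 2 Z (0.5616 /M²/min)
    2 X → Wa (0.1356 /M/min)

Turning 2 X into Wa moved the readings by 20 in units of the scatter. With my factor and my reckoned [X], I estimated loss over formation in the red run at 13 min at 1.22, above one. In the amber run, with [X] reckoned at 165 mM, the same estimate at 13 min was 0.539, below one, and the last two amber readings went up, from 48.8 mM to 51.3 mM.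

The data were generated by integration for an exercise; scatter was added.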